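The starting material still left is the reading to watch first, since what has gone from it has entered the open intermediate, and target is made from that.

common to all: starting material 10 mM; free catalyst 0.25 mM; second catalyst 0.25 mM

| flask | coupling partner | remark | time |
|---|---|---|---|
| amber | 20 mM | run made earlier |  |
| blue | 23 mM | run made earlier |  |
| ash | 11.0 mM |  | 1.0 h |
| cedar | 30.0 mM |  | 0.30 h |

- amber (time / min: target / %, starting material / %): 12.0: 8, 71; 25.0: 24, 53; 40.0: 40, 32; 50.0: 48, 25; 60.0: 52, 17
- blue (time / min: target / %, starting material / %): 5.00: 1, 86; 10.0: 6, 77; 15.0: 12, 65; 30.0: 30, 41; 60.0: 47, 21

(standard deviation of a reading: 1.5 percentage points)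

- what may be going on: second catalyst + open intermediate <-> catalyst intermediate; coupling partner + target -> over-reaction product; starting material + free catalyst -> free catalyst + open intermediate; coupling partner + catalyst intermediate -> second catalyst + target

- which of the two ends with the higher amount of target, in percent of the starting material charged ("neither" if they lie within 2 percentage points) (ash / cedar / neither)
- target at the end, in percent of the starting material charged, ash
- target at the end, in percent of the starting material charged, cedar

Free catalyst is given back in the step that consumes starting material, so I treat that loss as pseudo-first-order. Pooling the first and last readings of amber and blue gives what I call the feed constant, 0.0276 min⁻¹, the fraction of what remains that is fed onward each minute. Target starts at no rate at all, and the steepest stretch between amber's readings, from 12.0 min to 25.0 min, gives 0.0123 min⁻¹ of the charge, which stays below the opening feed.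

The feed slows as starting material falls, by a factor 0.191 at the end of ash and 0.609 at the end of cedar. Accumulated, it has delivered 80.9% of the charge in ash and 39.1% in cedar, and these are my ceilings for target. More coupling partner did not bring more target at 60.0 min: blue gave 47% against 52% in amber. So I do not scale with partner.

Instead I take the share of the feed found as target in those last readings, 0.611, which gives ash about 49.4%. Cedar is earlier, so its share lies between blue's at 15.0 min and at 30.0 min, giving 13.4% to 19.9%.

The forecast says ash ends higher, with ash at 30% (23% to 38%) and cedar at 20% (15% to 26%). It differs from my ash figure, holding that “coupling looks catalyst-limited, with rate roughly proportional to partner”; its ash figure is close to amber's last reading scaled with the coupling partner charged.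

The flasks give 54.0% target in ash and 17.2% in cedar, so ash ends higher.

    second catalyst + open intermediate ⇌ catalyst intermediate (K = 1700 L mol⁻¹, k = 6.40 L mol⁻¹ s⁻¹)
    coupling partner + target → over-reaction product (k = 0.0130 L mol⁻¹ s⁻¹)
    starting material + free catalyst → free catalyst + open intermediate (k = 1.90 L mol⁻¹ s⁻¹)
    coupling partner + catalyst intermediate → second catalyst + target (k = 2.90 L mol⁻¹ s⁻¹)

Ash leaves 18.1% starting material, and its share of the feed found as target is 0.660, above my 0.611, while the forecast's ash figure stands 24 percentage points low. The neighbouring flask is ash with 1.0 mM of second catalyst. The feed constant again gives 80.9% delivered, and that flask leaves 18.1% starting material, level with ash. Its share rises to 0.840, and target reaches 68.8%.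

(The data are calculated from invented constants; noise was put on by code.)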